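**Numbering used throughout:** 1 methyl dihydroferulate; 2 its 5-formyl derivative; 3 benzyl ether of 2; 4 nitromethane; 5 nitroaldol (in flask); 6 ring-A nitrostyrene; 7 (E)-4-methoxybut-3-en-2-one; 8 its lithium dienolate (in flask); 9 dienyl triflate; 10 methyl 3-iodopropanoate; 11 its zinc reagent (in flask); 12 diene; 13 cycloadduct; 14 oxime (in flask); 15 cyclohexenone; 16 dienone tautomer (in flask); 17 biaryl phenol diester; 18 benzyl-protected diacid; 19 target.

## Analysis of the target

Compound 19 is a biphenyl in which each ring carries, counted from the ring-joining carbon C1 (C1'), a free hydroxyl at C2 (C2'), a methoxy group at C3 (C3') and a 2-carboxyethyl chain at C5 (C5'); C4 and C6 are unsubstituted. The two halves are constitutionally identical, so the molecule is a dimer of dihydroferulic acid joined through the carbons ortho to the phenolic oxygens. There is no stereocentre, and with only hydroxyl and hydrogen next to the aryl–aryl bond the axis rotates freely, so nothing stereochemical has to be controlled in the final product. The sensitive functions are the two para-alkylated guaiacol units, which are easily oxidised (benzylic oxidation through quinone methides, further phenol coupling), especially as phenoxides, and the two carboxylic acids, which are best carried as methyl esters. The difficulty is to make a 2,2'-dioxygenated biaryl bond between two electron-rich 1,2,3,5-tetrasubstituted rings without regioisomers or oligomers. The plan rests on ring B: the neighbouring atoms C1' and C2' carry an aryl group and an oxygen, which is the pattern of a β-nitrostyrene dienophile if nitro stands in for the phenolic oxygen, while C3'–C4'–C5'–C6', with methoxy at C3' and the chain at C5', is a 1-methoxy-3-alkylbutadiene. Ring B can therefore be grown onto an intact ring A by a [4+2] cycloaddition and aromatised afterwards.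

## Retrosynthetic reasoning

**19 ⇒ 18 ⇒ 17 (O–benzyl bond and ester C–O bonds).** The last two operations only unmask functional groups. The acids are carried as the methyl esters that 1 already has, and the ring-A hydroxyl as a benzyl ether. The benzyl group is needed because a free hydroxyl ortho to a nitrovinyl group would open oxa-Michael and chelation pathways around the cycloaddition. Saponification is placed on 17 and hydrogenolysis last, so the fully deprotected, oxidation-prone bis-phenol is never exposed to base.

**17 ⇒ 15 (ring B taken out of the aromatic oxidation level).** Adding two hydrogens back at C1' and C6' of the phenol ring of 17 gives 15, a 2-methoxycyclohex-3-enone whose carbonyl carbon is C2'. This is the price of building ring B by cycloaddition, and it is one dehydrogenation, passing through the in-flask tautomer 16. The forward reaction must remove H2 without attacking its own product, a para-alkylated guaiacol that high-potential quinone oxidants oxidise at the benzylic position. A palladium-catalysed aerobic dehydrogenation is therefore planned in place of a quinone.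

**15 ⇒ 13 (C2'=O from C2'–N).** The carbonyl is traced back to a secondary nitro group. Nitro does three jobs: it makes the dienophile electrophilic, it fixes the regiochemistry of ring closure, and it is a latent carbonyl. The forward Nef reaction must not pass through a nitronate salt under basic conditions, because the C3' methoxy group is β to the nitronate carbon and would be expelled. A reductive Nef reaction with a trivalent titanium salt in weakly acidic water, through oxime 14, meets this condition.

**13 ⇒ 6 + 12 (C1'–C6' and C2'–C3').** These are the only two bonds whose cleavage leaves ring A intact and turns the biaryl bond into the aryl–vinyl bond of a styrene. Ring B is divided into a two-carbon piece carrying nitrogen and aryl (6) and a four-carbon piece carrying methoxy and the chain (12). No coupling between two hindered, electron-rich arenes is needed. The forward step has to deliver one regiochemistry only; its three stereocentres are erased later.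

**6 ⇒ 3 + 4, 3 ⇒ 2 ⇒ 1 (nitroalkene C=C, benzyl ether, aryl–CHO bond).** The nitroalkene is the condensation product of aldehyde 3 with nitromethane 4 through nitroaldol 5. The formyl group of 2 comes from electrophilic formylation of 1. In 1 the position para to the hydroxyl is occupied by the chain, so the single free ortho position is the only site, and that carbon is the future C1 of ring A.

**12 ⇒ 9 + 10, 9 ⇒ 7 (sp2–sp3 bond between diene C3 and the chain).** The diene is cut between its methylidene-bearing carbon and the chain, giving dienyl triflate 9 and the zinc reagent 11 made from iodide 10. Cutting here means the (E)-enol ether, without which the diene cannot reach the s-cis form, is bought with commercial 7 and never touched; 7 is converted into 9 through its kinetic dienolate 8. Disconnections that form the enol ether or the methylidene group by olefination would give E/Z mixtures or put a strongly basic ylide next to an enolisable ketone and an ester. Acylation of a simple vinyl ether by an unactivated, enolisable acid chloride is not dependable (ketene formation, acid-induced polymerisation of the enol ether).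

## Alternatives that were turned down

**Alternative 1:** Both side chains are disconnected first, at the bond between the ring carbon para to each oxygen and its benzylic CH2 group, and traced back to allyl groups delivered from the phenolic oxygens of the bis-allyl ether A1. In the forward key step A1 is heated. Both ortho positions of each aryl allyl ether in A1 are occupied, so each allyl group moves by a [3,3] shift to an ortho carbon and on by a Cope shift to the para carbon, and enolisation gives the diallyl biphenol A2; no ring closes.
- Structures: A1 is 2,2'-bis(allyloxy)-3,3'-dimethoxybiphenyl, and A2 is 5,5'-diallyl-3,3'-dimethoxybiphenyl-2,2'-diol.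
- For: the rearrangement of A1 is thermal and reagent-free, uses the symmetry of the target, installs both chains in one flask, and creates no stereocentre. The para-Claisen rearrangement of di-ortho-substituted aryl allyl ethers is dependable, arguably more so than an intermolecular cycloaddition, and on that point this alternative is stronger.
- Against: the ether A1 has to be made from the parent biphenol A3, which already contains the difficult biaryl bond. A3 is 3,3'-dimethoxybiphenyl-2,2'-diol. Oxidative coupling of a simple ortho-methoxyphenol with a free para position does not give it selectively, so A3 needs its own directed synthesis. A2 also has the chains at the wrong oxidation level: each terminal alkene must be hydroborated and then oxidised to the acid, which with electron-rich phenols present calls for protection and deprotection.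
- Comparison: counting the synthesis of A3, its bis-allylation to A1, the rearrangement to A2, protection, hydroboration, oxidation and deprotection, the length is no shorter than the chosen route. The chosen route carries both chains at the final oxidation level from compound 1 onwards and makes the aryl–aryl junction without any preformed biphenol.

**Alternative 2:** Both benzene rings are disconnected at once, at C3–C4 and C1–C6 of each ring. The two carbonyl carbons of the diketone A4 (1,6-dimethoxyhexane-2,5-dione) become the two hydroxyl-bearing ring carbons, and its central CH2–CH2 unit becomes the biaryl bond. In the forward key step, under an alkoxide base, each ketone of A4 condenses through both α-methylene groups with the two electrophilic termini of the vinamidinium salt A5, which carries the ester chain on its central carbon. Four C–C bonds form, the amine units are lost, and both rings close as phenols to give A6, the dimethyl ester of the target.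
- For: this is the most convergent plan. One step gives the complete skeleton at the right oxidation level and only saponification of A6 remains. In step count and convergence it is clearly stronger than the chosen route.
- Against: this [3+3] benzannulation is at its best with ketones flanked by acidified methylenes, whereas A4 offers an α-methoxy methylene and an unactivated one. Under the same base a 1,4-diketone can close on itself by intramolecular aldol condensation to a cyclopentenone, which needs no second component. After the first ring has formed, the second annulation must start from a methylene attached to a phenoxide-bearing ring, so stalling at a half-annulated stage is likely. Both A4 and A5 have to be prepared.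
- Comparison: the whole risk sits in one step with several competing pathways and no point at which to intervene. The chosen route is longer, but each bond is made between polarity-matched partners and each failure mode can be treated separately.

**Alternative 3:** The two aryl C–O bonds of the hydroxyl groups are disconnected, both phenolic oxygens coming from formyl groups. This leads to the biphenyl dialdehyde A7, itself the product of oxidative cleavage of the C9–C10 bond of the 1,8-dimethoxyphenanthrene A9, which would come from photocyclisation of the symmetric stilbene A10. In the forward key step A7 reacts with a peracid in a double Dakin-type oxidation: the peracid adds to each formyl group and the electron-rich aryl group migrates to oxygen, giving the bis(aryl formate) A8, which is then solvolysed; no ring closes.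
- For: aryl migration is reliable for aldehydes with an ortho alkoxy group, which both formyl groups of A7 have. The route is symmetric, and the biaryl bond is inherited from a photocyclisation rather than made by a hindered coupling. In the robustness of its final oxygenation it is at least as good as the Nef and dehydrogenation pair of the chosen route.
- Against: C9 and C10 of A9 are built in only to be excised. The aryl unit of A10 has its vinyl group para to the chain, so it does not derive from a ferulate and needs a separate, regiochemically delicate synthesis. Photocyclisation of an ortho-methoxystilbene can also close at the methoxy-bearing carbon with loss of the methoxy group. The two formyl groups of A7 each sit between two ortho substituents and face each other, which slows peracid addition and invites hydrate or cyclic peroxide formation.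
- Comparison: stilbene A10, phenanthrene A9, cleavage to A7, oxidation to A8 and solvolysis make the route at least as long as the chosen one. The chosen route introduces the ring-B phenolic oxygen as the nitro group that also drives the ring construction, with no carbon added and removed.

Key step: step 6

Remark: compounds 5, 13, 14, 15 and 16 are racemic, and their SMILES show one enantiomer and therefore relative configuration only; the counter-ion of vinamidinium salt A5 is taken to be hexafluorophosphate.

## Route

Step 1
Reactants: 1 methyl 3-(4-hydroxy-3-methoxyphenyl)propanoate
Product: 2 methyl 3-(3-formyl-4-hydroxy-5-methoxyphenyl)propanoate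
Conditions: hexamethylenetetramine (2 equiv), CF3CO2H, 90 °C; then 3 M aq. HCl, rt
Reagents that add atoms: hexamethylenetetramine, C1N2CN3CN1CN(C2)C3 (formyl carbon); water, O (formyl oxygen)
Why: Duff formylation: the iminium ion released from protonated hexamethylenetetramine attacks the only free position ortho to the phenolic hydroxyl (para is blocked by the chain), and the benzylamine formed is oxidised by internal hydride transfer and hydrolysed to the aldehyde. The ring carbon that is formylated is the future biaryl carbon C1 of ring A.

Step 2
Reactants: 2 methyl 3-(3-formyl-4-hydroxy-5-methoxyphenyl)propanoate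
Product: 3 methyl 3-[4-(benzyloxy)-3-formyl-5-methoxyphenyl]propanoate
Conditions: BnBr, K2CO3, DMF, 60 °C
Reagents that add atoms: benzyl bromide, BrCc1ccccc1
Why: Williamson etherification of the phenoxide (SN2 at the benzylic carbon). The benzyl ether shuts off oxa-Michael and chelation chemistry of an ortho-hydroxy nitrostyrene and is stable to every step before the final hydrogenolysis.

Step 3
Reactants: 3 methyl 3-[4-(benzyloxy)-3-formyl-5-methoxyphenyl]propanoate; 4 nitromethane
Product: 6 methyl 3-[4-(benzyloxy)-3-methoxy-5-[(E)-2-nitroethenyl]phenyl]propanoate, via nitroaldol 5 (not isolated)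
Conditions: MeNO2 (excess), NH4OAc, AcOH, 100 °C
Reagents that add atoms: none
Why: Henry (nitroaldol) condensation under ammonium acetate catalysis; nitroaldol 5 dehydrates in hot acetic acid to the conjugated nitroalkene, whose (E)-geometry is the thermodynamically favoured one. Ester and benzyl ether are inert to these weakly acidic conditions.

Step 4
Reactants: 7 (E)-4-methoxybut-3-en-2-one
Product: 9 (E)-4-methoxybuta-1,3-dien-2-yl trifluoromethanesulfonate, via lithium dienolate 8 (not isolated)
Conditions: LiN(SiMe3)2, THF, −78 °C; then PhNTf2, −78 to 0 °C; cold aq. NH4Cl quench
Reagents that add atoms: N-phenylbis(trifluoromethanesulfonimide), O=S(=O)(N(c1ccccc1)S(=O)(=O)C(F)(F)F)C(F)(F)F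
Why: Kinetic deprotonation of the methyl group of the vinylogous ester gives the cross-conjugated lithium dienolate, which is sulfonylated on oxygen by the triflimide (enol triflate formation). The (E)-enol ether takes no part and keeps its geometry.

Step 5
Reactants: 9 (E)-4-methoxybuta-1,3-dien-2-yl trifluoromethanesulfonate; 10 methyl 3-iodopropanoate
Product: 12 methyl (E)-6-methoxy-4-methylidenehex-5-enoate, via alkylzinc iodide 11 (not isolated)
Conditions: 10, Zn dust, LiCl, THF, 25–40 °C; then 9, Pd(PPh3)4 (5 mol%), THF, 25–50 °C; neutral work-up
Reagents that add atoms: none
Why: Negishi sp2–sp3 cross-coupling: zerovalent palladium inserts into the alkenyl C–OTf bond, the ester-stabilised zinc homoenolate 11 transmetallates, and reductive elimination forms the C–C bond. The organozinc tolerates the methyl ester, and the enol ether geometry is untouched.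

Step 6
Reactants: 6 methyl 3-[4-(benzyloxy)-3-methoxy-5-[(E)-2-nitroethenyl]phenyl]propanoate; 12 methyl (E)-6-methoxy-4-methylidenehex-5-enoate
Product: 13 methyl 3-[rel-(3,4-cis,4,5-trans)-5-[2-(benzyloxy)-3-methoxy-5-(3-methoxy-3-oxopropyl)phenyl]-3-methoxy-4-nitrocyclohex-1-en-1-yl]propanoate (racemic)
Conditions: 12 (2 equiv), PhMe, 110 °C, sealed tube, BHT (cat.), acid-free glassware
Reagents that add atoms: none
Why: This is a normal-electron-demand Diels–Alder reaction in which the HOMO of diene 12, raised by the 1-methoxy and 3-alkyl groups and largest at the unsubstituted CH2 terminus, meets the LUMO of nitroalkene 6, largest at the aryl-bearing carbon, so bonding is concerted but more advanced at C1'–C6' than at C2'–C3'. The closest known reaction type is the thermal cycloaddition of β-nitrostyrenes with 1-alkoxybutadienes to 3-alkoxy-4-nitro-5-arylcyclohexenes. Ring B closes as a six-membered carbocycle in one intermolecular [4+2] event, suprafacial on both partners, with the diene in the s-cis conformation that only the (E)-enol ether reaches without strain. C1' and C2' are set trans because the (E)-geometry of 6 is transferred stereospecifically. C3' is set relative to C2' by the endo preference of the nitro group (secondary overlap and the dipolar character of the transition state), which places methoxy and nitro cis; any exo adduct is carried along, since it converges later. The product is racemic because neither partner is chiral, and all three centres vanish on aromatisation. The only selectivity the step must deliver is regiochemistry (nitro next to methoxy, aryl next to CH2), and it is secured because the directing effects of the 1-methoxy group and of the 3-alkyl group point to the same diene terminus. A radical inhibitor and exclusion of acid protect the dienol ether during heating.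

Step 7
Reactants: 13 methyl 3-[rel-(3,4-cis,4,5-trans)-5-[2-(benzyloxy)-3-methoxy-5-(3-methoxy-3-oxopropyl)phenyl]-3-methoxy-4-nitrocyclohex-1-en-1-yl]propanoate
Product: 15 methyl 3-[rel-(3,5-trans)-5-[2-(benzyloxy)-3-methoxy-5-(3-methoxy-3-oxopropyl)phenyl]-3-methoxy-4-oxocyclohex-1-en-1-yl]propanoate, via oxime 14 (not isolated)
Conditions: aq. TiCl3 (ca. 5 equiv, in dilute HCl), NH4OAc (to pH ca. 3), THF–H2O, 0 °C to rt, Ar
Reagents that add atoms: water, O (carbonyl oxygen)
Why: Reductive Nef reaction: trivalent titanium reduces the aci-nitro form to oxime 14 and cleaves its N–O bond, and the resulting C=N bond is hydrolysed in the aqueous medium to the ketone. No nitronate salt is formed under basic conditions, so the C3' methoxy group is not expelled; the centres at C1' and C3' are now α to the carbonyl and may epimerise, which does not matter.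

Step 8
Reactants: 15 methyl 3-[rel-(3,5-trans)-5-[2-(benzyloxy)-3-methoxy-5-(3-methoxy-3-oxopropyl)phenyl]-3-methoxy-4-oxocyclohex-1-en-1-yl]propanoate
Product: 17 dimethyl 3,3'-[2-(benzyloxy)-2'-hydroxy-3,3'-dimethoxybiphenyl-5,5'-diyl]dipropanoate, via dienone tautomer 16 (not isolated)
Conditions: Pd(O2CCF3)2 (5 mol%), 2-(dimethylamino)pyridine (10 mol%), TsOH·H2O (20 mol%), O2 (1 atm), DMSO, 80 °C
Reagents that add atoms: none
Why: Palladium-catalysed aerobic dehydrogenation of a cyclohexenone to a phenol: a divalent palladium enolate undergoes β-hydride elimination across C1'–C6' to dienone 16, which tautomerises to the phenol, and O2 reoxidises the catalyst. A quinone oxidant is avoided because the product is a para-alkyl guaiacol, which such reagents oxidise further at the benzylic position.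

Step 9
Reactants: 17 dimethyl 3,3'-[2-(benzyloxy)-2'-hydroxy-3,3'-dimethoxybiphenyl-5,5'-diyl]dipropanoate
Product: 18 3,3'-[2-(benzyloxy)-2'-hydroxy-3,3'-dimethoxybiphenyl-5,5'-diyl]dipropanoic acid
Conditions: LiOH·H2O (6 equiv), THF–MeOH–H2O (degassed), rt; then 1 M HCl
Reagents that add atoms: lithium hydroxide, [Li+].[OH-] (hydroxyl oxygen of each carboxylic acid)
Why: Saponification of both methyl esters by acyl–oxygen cleavage. Degassed solvents keep the single phenoxide from air oxidation, and acidification returns the diacid.

Step 10
Reactants: 18 3,3'-[2-(benzyloxy)-2'-hydroxy-3,3'-dimethoxybiphenyl-5,5'-diyl]dipropanoic acid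
Product: 19 3,3'-(2,2'-dihydroxy-3,3'-dimethoxybiphenyl-5,5'-diyl)dipropanoic acid
Conditions: H2 (1 atm), Pd/C (10%), MeOH–EtOAc, rt
Reagents that add atoms: none
Why: Hydrogenolysis of the aryl benzyl ether on palladium; nothing else in 18 is reducible under these conditions, and the target should be obtained after filtration and crystallisation without contact with base.

## Compound list

1 | methyl 3-(4-hydroxy-3-methoxyphenyl)propanoate | COC(=O)CCc1ccc(O)c(OC)c1 | starting material
2 | methyl 3-(3-formyl-4-hydroxy-5-methoxyphenyl)propanoate | COC(=O)CCc1cc(OC)c(O)c(C=O)c1 | intermediate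
3 | methyl 3-[4-(benzyloxy)-3-formyl-5-methoxyphenyl]propanoate | COC(=O)CCc1cc(OC)c(OCc2ccccc2)c(C=O)c1 | intermediate
4 | nitromethane | C[N+](=O)[O-] | starting material
5 | methyl 3-[4-(benzyloxy)-3-(1-hydroxy-2-nitroethyl)-5-methoxyphenyl]propanoate (racemic) | COC(=O)CCc1cc(OC)c(OCc2ccccc2)c(C(O)C[N+](=O)[O-])c1 | intermediate (not isolated)
6 | methyl 3-[4-(benzyloxy)-3-methoxy-5-[(E)-2-nitroethenyl]phenyl]propanoate | COC(=O)CCc1cc(OC)c(OCc2ccccc2)c(/C=C/[N+](=O)[O-])c1 | intermediate
7 | (E)-4-methoxybut-3-en-2-one | CC(=O)/C=C/OC | starting material
8 | lithium (E)-4-methoxybuta-1,3-dien-2-olate | [Li+].[O-]C(=C)/C=C/OC | intermediate (not isolated)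
9 | (E)-4-methoxybuta-1,3-dien-2-yl trifluoromethanesulfonate | C=C(OS(=O)(=O)C(F)(F)F)/C=C/OC | intermediate
10 | methyl 3-iodopropanoate | COC(=O)CCI | starting material
11 | (3-methoxy-3-oxopropyl)zinc iodide | COC(=O)CC[Zn]I | intermediate (not isolated)
12 | methyl (E)-6-methoxy-4-methylidenehex-5-enoate | COC(=O)CCC(=C)/C=C/OC | intermediate
13 | methyl 3-[rel-(3,4-cis,4,5-trans)-5-[2-(benzyloxy)-3-methoxy-5-(3-methoxy-3-oxopropyl)phenyl]-3-methoxy-4-nitrocyclohex-1-en-1-yl]propanoate (racemic) | COC(=O)CCC1=C[C@H](OC)[C@H]([N+](=O)[O-])[C@@H](c2cc(CCC(=O)OC)cc(OC)c2OCc2ccccc2)C1 | intermediate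
14 | methyl 3-[rel-(3,5-trans)-5-[2-(benzyloxy)-3-methoxy-5-(3-methoxy-3-oxopropyl)phenyl]-4-(hydroxyimino)-3-methoxycyclohex-1-en-1-yl]propanoate (racemic, oxime geometry not defined) | COC(=O)CCC1=C[C@H](OC)C(=NO)[C@@H](c2cc(CCC(=O)OC)cc(OC)c2OCc2ccccc2)C1 | intermediate (not isolated)
15 | methyl 3-[rel-(3,5-trans)-5-[2-(benzyloxy)-3-methoxy-5-(3-methoxy-3-oxopropyl)phenyl]-3-methoxy-4-oxocyclohex-1-en-1-yl]propanoate (racemic) | COC(=O)CCC1=C[C@H](OC)C(=O)[C@@H](c2cc(CCC(=O)OC)cc(OC)c2OCc2ccccc2)C1 | intermediate
16 | methyl 3-[5-[2-(benzyloxy)-3-methoxy-5-(3-methoxy-3-oxopropyl)phenyl]-3-methoxy-4-oxocyclohexa-1,5-dien-1-yl]propanoate (racemic) | COC(=O)CCC1=CC(OC)C(=O)C(c2cc(CCC(=O)OC)cc(OC)c2OCc2ccccc2)=C1 | intermediate (not isolated)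
17 | dimethyl 3,3'-[2-(benzyloxy)-2'-hydroxy-3,3'-dimethoxybiphenyl-5,5'-diyl]dipropanoate | COC(=O)CCc1cc(OC)c(O)c(-c2cc(CCC(=O)OC)cc(OC)c2OCc2ccccc2)c1 | intermediate
18 | 3,3'-[2-(benzyloxy)-2'-hydroxy-3,3'-dimethoxybiphenyl-5,5'-diyl]dipropanoic acid | O=C(O)CCc1cc(OC)c(O)c(-c2cc(CCC(=O)O)cc(OC)c2OCc2ccccc2)c1 | intermediate
19 | 3,3'-(2,2'-dihydroxy-3,3'-dimethoxybiphenyl-5,5'-diyl)dipropanoic acid | COc1cc(CCC(=O)O)cc(-c2cc(CCC(=O)O)cc(OC)c2O)c1O | target

## Step count and risk

Total step count: 10. Longest linear sequence: 8 steps (1 → 2 → 3 → 6 → 13 → 15 → 17 → 18 → 19, steps 1, 2, 3, 6, 7, 8, 9, 10); the diene branch 7 → 9 → 12 adds 2 steps.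

**Step 6 (key step).**
- Risk: the cycloaddition may be too slow, because the alkoxy-substituted ring A donates into the nitroalkene and lowers its electrophilicity. The dienol ether could then polymerise or hydrolyse before it reacts.
- Risk: the nitroalkene could instead react as a heterodiene across one double bond of 12, and the adduct could lose its methoxy or nitro group on prolonged heating.
- Fallback: it sets out from 6 and 12 and returns at 13, using the hetero-cycloaddition pathway deliberately. With SnCl4 in CH2Cl2 at −78 °C the nitroalkene, acting as a heterodiene, should add across the terminal double bond of 12. The aryl-bearing carbon bonds to the CH2 terminus and the nitronate oxygen to the chain-bearing carbon, giving the six-membered cyclic nitronate methyl 3-[4-[2-(benzyloxy)-3-methoxy-5-(3-methoxy-3-oxopropyl)phenyl]-6-[(E)-2-methoxyethenyl]-2-oxido-5,6-dihydro-4H-1,2-oxazin-2-ium-6-yl]propanoate F1. Warming F1 in toluene should trigger the [3,3] shift of the O-allyl nitronate, which forms C2'–C3', restores the nitro group and gives 13.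

**Step 7.**
- Risk: loss of the C3' methoxy group, either by β-elimination if a nitronate accumulates or by ionisation of the allylic ether in the acidic medium.
- Risk: the reduction may stall at the oxime, or the titanium reagent may cleave the α-methoxy group reductively from the ketone once it has formed.
- Fallback: it sets out from 13 and returns at 15. Reduction of the nitro group with Zn in AcOH–EtOH should give the primary amine methyl 3-[rel-(3,4-cis,4,5-trans)-4-amino-5-[2-(benzyloxy)-3-methoxy-5-(3-methoxy-3-oxopropyl)phenyl]-3-methoxycyclohex-1-en-1-yl]propanoate F2. F2 is condensed with 3,5-di-tert-butyl-1,2-benzoquinone; prototropic shift of the Schiff base and hydrolysis with aqueous oxalic acid should then release ketone 15 (oxidative transamination, no nitronate and no low-valent metal in contact with the ketone).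

**Step 8.**
- Risk: slow turnover, because the α-carbon C1' is tertiary and shielded by the ortho-disubstituted ring A, and over-oxidation of the phenol once it has formed.
- Not a risk: migration of the ring double bond into conjugation with the carbonyl may also occur, but both tautomers lead to the same phenol.
- Fallback: it sets out from 15 and returns at 17. Soft enolisation with tert-butyldimethylsilyl triflate and Et3N should give the silyl dienol ether methyl 3-[5-[2-(benzyloxy)-3-methoxy-5-(3-methoxy-3-oxopropyl)phenyl]-4-[(tert-butyldimethylsilyl)oxy]-3-methoxycyclohexa-1,3-dien-1-yl]propanoate F3. This cyclohexadiene is dehydrogenated with one equivalent of DDQ at 0 °C to the aryl silyl ether dimethyl 3,3'-[2-(benzyloxy)-2'-[(tert-butyldimethylsilyl)oxy]-3,3'-dimethoxybiphenyl-5,5'-diyl]dipropanoate F4. In F4 the phenol is masked and cannot be oxidised on to a quinone methide; Bu4NF then frees 17.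

**Step 5.**
- Risk: β-hydride elimination from the alkylpalladium intermediate, which would reduce the triflate instead of coupling it.
- Risk: incomplete zinc insertion, and hydrolysis of the acid-labile triflate or dienol ether on work-up.
- Fallback: it sets out from 7 and returns at 12. Dienolate 8, generated as in step 4, is alkylated with methyl bromoacetate (THF, N,N'-dimethylpropyleneurea, −78 to −30 °C) to methyl (E)-6-methoxy-4-oxohex-5-enoate F5. The ketone of F5 is then methylenated by a Wittig reaction with Ph3PCH3Br and KN(SiMe3)2 under lithium-free conditions to give 12.

## Further compounds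

F1 | step 6 | methyl 3-[4-[2-(benzyloxy)-3-methoxy-5-(3-methoxy-3-oxopropyl)phenyl]-6-[(E)-2-methoxyethenyl]-2-oxido-5,6-dihydro-4H-1,2-oxazin-2-ium-6-yl]propanoate (racemic, diastereomer mixture) | COC(=O)CCC1(/C=C/OC)CC(c2cc(CCC(=O)OC)cc(OC)c2OCc2ccccc2)C=[N+]([O-])O1
F2 | step 7 | methyl 3-[rel-(3,4-cis,4,5-trans)-4-amino-5-[2-(benzyloxy)-3-methoxy-5-(3-methoxy-3-oxopropyl)phenyl]-3-methoxycyclohex-1-en-1-yl]propanoate (racemic) | COC(=O)CCC1=C[C@H](OC)[C@H](N)[C@@H](c2cc(CCC(=O)OC)cc(OC)c2OCc2ccccc2)C1
F3 | step 8 | methyl 3-[5-[2-(benzyloxy)-3-methoxy-5-(3-methoxy-3-oxopropyl)phenyl]-4-[(tert-butyldimethylsilyl)oxy]-3-methoxycyclohexa-1,3-dien-1-yl]propanoate (racemic) | COC(=O)CCC1=CC(OC)=C(O[Si](C)(C)C(C)(C)C)C(c2cc(CCC(=O)OC)cc(OC)c2OCc2ccccc2)C1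
F4 | step 8 | dimethyl 3,3'-[2-(benzyloxy)-2'-[(tert-butyldimethylsilyl)oxy]-3,3'-dimethoxybiphenyl-5,5'-diyl]dipropanoate | COC(=O)CCc1cc(OC)c(O[Si](C)(C)C(C)(C)C)c(-c2cc(CCC(=O)OC)cc(OC)c2OCc2ccccc2)c1
F5 | step 5 | methyl (E)-6-methoxy-4-oxohex-5-enoate | COC(=O)CCC(=O)/C=C/OC
A1 | alternative 1 | 2,2'-bis(allyloxy)-3,3'-dimethoxybiphenyl | C=CCOc1c(OC)cccc1-c1cccc(OC)c1OCC=C
A2 | alternative 1 | 5,5'-diallyl-3,3'-dimethoxybiphenyl-2,2'-diol | C=CCc1cc(OC)c(O)c(-c2cc(CC=C)cc(OC)c2O)c1
A3 | alternative 1 | 3,3'-dimethoxybiphenyl-2,2'-diol | COc1cccc(-c2cccc(OC)c2O)c1O
A4 | alternative 2 | 1,6-dimethoxyhexane-2,5-dione | COCC(=O)CCC(=O)COC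
A5 | alternative 2 | [3-(dimethylamino)-2-(3-methoxy-3-oxopropyl)prop-2-en-1-ylidene]dimethylammonium hexafluorophosphate | CN(C)C=C(CCC(=O)OC)C=[N+](C)C.F[P-](F)(F)(F)(F)F
A6 | alternative 2 | dimethyl 3,3'-(2,2'-dihydroxy-3,3'-dimethoxybiphenyl-5,5'-diyl)dipropanoate | COC(=O)CCc1cc(OC)c(O)c(-c2cc(CCC(=O)OC)cc(OC)c2O)c1
A7 | alternative 3 | dimethyl 3,3'-(2,2'-diformyl-3,3'-dimethoxybiphenyl-5,5'-diyl)dipropanoate | COC(=O)CCc1cc(OC)c(C=O)c(-c2cc(CCC(=O)OC)cc(OC)c2C=O)c1
A8 | alternative 3 | dimethyl 3,3'-[2,2'-bis(formyloxy)-3,3'-dimethoxybiphenyl-5,5'-diyl]dipropanoate | COC(=O)CCc1cc(OC)c(OC=O)c(-c2cc(CCC(=O)OC)cc(OC)c2OC=O)c1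
A9 | alternative 3 | dimethyl 3,3'-(1,8-dimethoxyphenanthrene-3,6-diyl)dipropanoate | COC(=O)CCc1cc(OC)c2ccc3c(OC)cc(CCC(=O)OC)cc3c2c1
A10 | alternative 3 | dimethyl 3,3'-[(E)-ethene-1,2-diylbis(3-methoxy-4,1-phenylene)]dipropanoate | COC(=O)CCc1ccc(/C=C/c2ccc(CCC(=O)OC)cc2OC)c(OC)c1
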